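## Structural features

Eremophilane numbering is used throughout: ring A is the saturated ring C1–C2–C3–C4–C5–C10, and ring B is the cross-conjugated cyclohexa-2,5-dienone C5–C6=C7–C8(=O)–C9=C10. The rings share the C5–C10 bond, and C5 is the quaternary sp3 carbon of the dienone and carries the angular methyl (C14). Ring A holds four stereocenters: C1 (OH, allylic and γ to the C8 carbonyl), C3 (angelate), C4 (CH3, C15) and C5. The SMILES decodes to 1R,3S,4R,5R, with all four substituents on the same face (β) and C3/C4/C5 contiguous. Because ring B is flat, the C5 methyl must be axial on ring A, so the C1 and C3 oxygens are 1,3-diaxial to it and to each other, a congested arrangement that is best set under kinetic control. C7 carries a 2-hydroperoxypropan-2-yl group (C11), a tertiary allylic hydroperoxide that will not survive hydrides, phosphines, transition-metal redox chemistry or strong acid. The (Z)-2-methylbut-2-enoate isomerizes readily to the E ester, the 1,3-diaxial hydroxy ester can suffer acyl migration, and the γ-hydroxy dienone is sensitive to acid. The real difficulty is the quaternary C5 inside a dienone ring, with three further ring A stereocenters that must all end up syn to its methyl. The key step exploits the fact that ring B (C8=O, C6=C7, C9=C10, sp3 C5 bearing CH3) is the dearomatized form of a 4-methylphenol: C8 is the phenol carbon, C5 its para carbon, and C10 the meta carbon that carries the ring A chain.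

## Logic of the disconnections

22 is cut at the C11–O bond back to 20. The hydroperoxide is the most fragile group and must enter last, under neutral radical conditions. This leaves an isopropenyl group on C7. The forward step must deliver H and O2 in the Markovnikov sense to the one 1,1-disubstituted alkene, in the presence of three trisubstituted electron-poor alkenes, a free alcohol and a Z-enoate.

20 is cut at the C1–H bond back to 19, and 19 at the C1 ketal C–O bonds back to 18. A C1 ketone next to the axial C5 methyl can only be reduced from the open face, which gives the 1β alcohol. Keeping C1 masked until after acylation makes O3 the only hydroxyl when the ester is formed, so no protecting group is needed on O1. The forward steps need a mild hydrolysis that spares a β-acyloxy ketone, and a 1,2-reduction selective for C1 over C8.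

18 is cut at the acyl–O3 bond into 15 and 16. The Z-enoate is brought in late so that it meets as few reagents as possible. The forward step must acylate a hindered axial alcohol without Z-to-E isomerization.

15 is cut at the C7–C11 bond into 13 and 14, and 13 at the C7–I bond back to 12. An isopropenyl group on the arene would not survive the allylic oxidation at C3, so ring B stays unsubstituted at C7 until ring A is complete. The forward step needs α-iodination at C7 and not at C9.

12 is cut at the C4–H and C3–H bonds back to 9. Both stereocenters have their hydrogen on the face opposite the angular methyl, so both can come from one exo-methylene ketone by proton and hydride delivery to that open face. This removes two stereocenters in one operation. The forward step needs kinetic protonation of an enolate and a hindered hydride, with no equilibration of the intermediate ketone.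

9 is cut at the C3=O bond back to 7. In 7 the exocyclic alkene makes C3 the only allylic CH2 (C5 is quaternary), so an allylic oxidation needs no regiocontrol. The C3 configuration of the first-formed alcohol does not matter.

7 is cut at the C4–C5 bond back to 6; this is the key disconnection. In one sentence: ring A is closed and the quaternary C5 created by a palladium-catalysed, enantioselective dearomative alkenylation of the achiral bromoalkenyl phenol 6. The cut removes ring A, the quaternary stereocenter and the whole dienone, and leaves a flat arene with no stereocenter. The forward step must bond the alkenyl carbon to the para carbon (not the ortho carbon) and choose one face of the phenolate. The three remaining stereocenters (C4, C3, C1) are then relayed from C5.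

6 is cut at the ketal C–O bonds back to 5, 5 at the C2–C3 bond into 2 and 3, and 2 at the C1–CH3 bond back to 1. These are routine: an enolate allylation and a ketone synthesis from a carboxylic acid. The only demand is C-alkylation of the ketone enolate in the presence of the phenolate.

## Other disconnections considered

Alternative 1: (the first that comes to mind) cut C5–C6 and C9–C10 by a Robinson annulation.
- Forward key step: the proline-catalysed Hajos–Parrish–Eder–Sauer–Wiechert annulation would give enedione A1 with C5 set; Wittig methylenation of its saturated ketone would give A2.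
- Why the chosen plan is preferred: A1 and A2 carry ring B only at the enone level and ring A with no oxygen at C1 or C3. The C6=C7 double bond, the C1 oxygen (a γ-oxidation that would have to occur syn to the angular methyl and to an axial C3 substituent), the C3 oxygen and the C7 side chain would each need a separate oxidation. The arene of the chosen route already holds C8=O, both ring B double bonds and the C1 carbonyl.

Alternative 2: cut the same C4–C5 bond with reversed polarity.
- Forward key step: oxidative dearomatization (PhI(OAc)2 or anodic) of phenol A3, whose ethyl ketone enol would attack the phenoxonium ion at C5 to give diketone A4 with the C3 carbonyl and C15 in place.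
- Why the chosen plan is preferred: in A4 the C4 configuration would come from the enol geometry and a chair-versus-boat transition state, with nothing that favours one. It is also epimerizable, with no clear thermodynamic preference for the 4,5-cis isomer, because an equatorial C4 methyl is gauche to both C5 substituents. C5 would have to be induced by the C1 silyloxy group alone, where allylic strain and the developing 1,3-diaxial interaction pull in opposite directions. The chosen plan sets C5 by catalyst control on an achiral substrate and defers C4 to a protonation with a decisive facial bias.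

Alternative 3: cut C1–C10 by a desymmetrizing intramolecular Stetter reaction.
- Forward key step: a chiral triazolium carbene would convert the prochiral cyclohexadienone aldehyde A5 into the cis-fused diketone A6.
- Why the chosen plan is preferred: A5 already contains the C4–C5 bond, so its preparation would need an intermolecular dearomative C-alkylation of a 4-methylphenol by a secondary carbon, for which no reliable method exists, with C3 and C4 set beforehand in an open chain. The Stetter step consumes the C9=C10 double bond, which must be put back, and creates an extra stereocenter at C10. The hard bond is only moved into the preparation of A5.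

Key step: step 4

Assumption: (R)-AntPhos stands for the P-chiral ligand 4-(anthracen-9-yl)-3-tert-butyl-2,3-dihydro-1,3-benzoxaphosphole; its sense of induction with an alkenyl bromide cannot be predicted, and the enantiomer that delivers (4'aR)-7 is meant.

## Steps

Step 1
Reactants: 1 5-hydroxy-2-methylbenzoic acid
Product: 2 1-(5-hydroxy-2-methylphenyl)ethan-1-one
Conditions: MeLi (3.5 equiv), THF, 0 °C to rt; inverse quench into cold aq. HCl
Reagents that add atoms: methyllithium, [Li]C
Why: Addition of methyllithium to a lithium carboxylate stops at the gem-diolate, which collapses to the methyl ketone only on work-up (ketone synthesis from a carboxylic acid); two equivalents are consumed by the two acidic OH groups.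

Step 2
Reactants: 2 1-(5-hydroxy-2-methylphenyl)ethan-1-one; 3 2,3-dibromoprop-1-ene
Product: 5 4-bromo-1-(5-hydroxy-2-methylphenyl)pent-4-en-1-one, via dilithium enolate phenolate 4 (not isolated)
Conditions: LiN(i-Pr)2 (2.2 equiv), THF, −78 °C; then 3 (1.0 equiv), −78 to −20 °C; aq. HCl work-up
Reagents that add atoms: none
Why: Enolate allylation (SN2 at the allylic bromide; the vinylic bromide is inert to substitution); in THF at low temperature the lithium phenolate is far less nucleophilic than the ketone enolate, so the new bond should form at C2.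

Step 3
Reactants: 5 4-bromo-1-(5-hydroxy-2-methylphenyl)pent-4-en-1-one
Product: 6 3-[2-(3-bromobut-3-en-1-yl)-1,3-dioxolan-2-yl]-4-methylphenol
Conditions: ethylene glycol (5 equiv), TsOH·H2O (5 mol%), benzene, reflux, Dean–Stark trap
Reagents that add atoms: ethane-1,2-diol, OCCO
Why: Acid-catalysed ketalization with azeotropic removal of water; it carries C1 at the ketone oxidation level, removes every enolizable proton before the base-mediated key step and makes the benzylic carbon quaternary.

Step 4
Reactants: 6 3-[2-(3-bromobut-3-en-1-yl)-1,3-dioxolan-2-yl]-4-methylphenol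
Product: 7 (4'aR)-4'a-methyl-4'-methylidene-3',4'-dihydro-2'H-spiro[[1,3]dioxolane-2,1'-naphthalen]-7'(4'aH)-one
Conditions: Pd(OAc)2 (5 mol%), (R)-AntPhos (10 mol%), K2CO3 (2.0 equiv), degassed toluene, 90 °C
Reagents that add atoms: none
Why: Zerovalent palladium (formed in situ from Pd(OAc)2 and the phosphine) adds oxidatively to the C4–Br bond, carbonate converts the phenol into its potassium phenolate, and the phenolate attacks the alkenylpalladium bromide through its para carbon C5 to give a seven-membered C-bound palladacycle in which ring B is already a cyclohexadienone; C(sp2)–C(sp3) reductive elimination then forms C4–C5 and returns zerovalent palladium. The closest known reaction type is the palladium-catalysed dearomative cyclization of 3-tethered 4-alkylphenols onto an aryl bromide, which gives fused 4a-alkyl dienones enantioselectively with P-chiral monophosphines; alkenylpalladium intermediates are also known to dearomatize phenols at the para carbon in spiroannulations, so the step is that reaction applied to a 2-bromoalkene. Ring A is closed in a six-membered mode by reductive elimination from the palladacycle, with the alkene left exocyclic (exo with respect to the alkenyl unit). The only new stereocenter is C5: the ligand decides on which face of the flat, achiral phenolate the Pd–C5 and then the C4–C5 bond are made, the methyl group is pushed to the other face, and no stereocenter in the substrate competes. The step needs para (C5) over ortho (C9) C-attack, which would rearomatize to a tetralin: C5 carries the largest coefficient of the phenolate HOMO and is made more electron-rich by its methyl group, while C9 lies between the O–K group and the ring carbon that bears the bulky ketal and is screened from a ligated palladium. It also needs C- over O-attack, which geometry secures because the phenolate oxygen cannot reach C4. The ketal leaves no enolizable proton in substrate or product, so no enolate can compete, and its gem-dialkoxy carbon favours the folded conformer needed for closure (Thorpe–Ingold effect).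

Step 5
Reactants: 7 (4'aR)-4'a-methyl-4'-methylidene-3',4'-dihydro-2'H-spiro[[1,3]dioxolane-2,1'-naphthalen]-7'(4'aH)-one
Product: 9 (4'aR)-4'a-methyl-4'-methylidene-2'H-spiro[[1,3]dioxolane-2,1'-naphthalene]-3',7'(4'H,4'aH)-dione, via allylic alcohol 8 (not isolated)
Conditions: SeO2 (0.5 equiv), t-BuOOH (3 equiv), CH2Cl2, rt; crude alcohol then Dess–Martin periodinane (1.5 equiv), NaHCO3, CH2Cl2, 0 °C to rt
Reagents that add atoms: selenium dioxide, O=[Se]=O (source of the C3 oxygen; regenerated by tert-butyl hydroperoxide, CC(C)(C)OO)
Why: Allylic oxidation by ene reaction and [2,3]-sigmatropic shift; C3 is the only allylic position that bears hydrogen and the electron-poor dienone alkenes should not react, so the site is fixed. The C3 configuration of 8 is irrelevant because Dess–Martin oxidation takes both epimers to enone 9.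

Step 6
Reactants: 9 (4'aR)-4'a-methyl-4'-methylidene-2'H-spiro[[1,3]dioxolane-2,1'-naphthalene]-3',7'(4'H,4'aH)-dione
Product: 12 (3'S,4'R,4'aR)-3'-hydroxy-4',4'a-dimethyl-3',4'-dihydro-2'H-spiro[[1,3]dioxolane-2,1'-naphthalen]-7'(4'aH)-one, via lithium enolate 10 (not isolated), via ketone 11 (not isolated)
Conditions: LiBH(s-Bu)3 (1.05 equiv), THF, −78 °C; AcOH (1.05 equiv), −78 °C; then LiBH(s-Bu)3 (1.5 equiv), −78 °C; AcOH quench
Reagents that add atoms: none
Why: Conjugate reduction of the unhindered exocyclic enone gives enolate 10, which should be protonated at C4 on the face opposite the axial C5 methyl (axial protonation) to give the 4β-methyl ketone 11 with the 4,5-cis relationship. The second portion of the hindered hydride should attack the C3 carbonyl from the same open face, because the other face is closed by the syn-axial C5 methyl and the axial ketal oxygen, giving the axial 3β alcohol. The epimerizable ketone 11 is never isolated, and the exocyclic enone and the saturated ketone react faster than the hindered dienone.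

Step 7
Reactants: 12 (3'S,4'R,4'aR)-3'-hydroxy-4',4'a-dimethyl-3',4'-dihydro-2'H-spiro[[1,3]dioxolane-2,1'-naphthalen]-7'(4'aH)-one
Product: 13 (3'S,4'R,4'aS)-3'-hydroxy-6'-iodo-4',4'a-dimethyl-3',4'-dihydro-2'H-spiro[[1,3]dioxolane-2,1'-naphthalen]-7'(4'aH)-one
Conditions: I2 (2 equiv), pyridine/CH2Cl2 (1:1), 0 °C to rt
Reagents that add atoms: iodine, II
Why: α-Iodination of an enone (pyridine adds to the β-carbon, the enolate is iodinated, pyridine is lost); only C6 is a β-carbon that still carries hydrogen (C10 is fully substituted), so iodine should enter at C7 alone. The descriptor at C4'a changes to S only because iodine alters the priorities.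

Step 8
Reactants: 13 (3'S,4'R,4'aS)-3'-hydroxy-6'-iodo-4',4'a-dimethyl-3',4'-dihydro-2'H-spiro[[1,3]dioxolane-2,1'-naphthalen]-7'(4'aH)-one; 14 4,4,5,5-tetramethyl-2-(prop-1-en-2-yl)-1,3,2-dioxaborolane
Product: 15 (3'S,4'R,4'aR)-3'-hydroxy-4',4'a-dimethyl-6'-(prop-1-en-2-yl)-3',4'-dihydro-2'H-spiro[[1,3]dioxolane-2,1'-naphthalen]-7'(4'aH)-one
Conditions: PdCl2(dppf) (5 mol%), K3PO4 (3 equiv), THF/H2O (10:1), 50 °C
Reagents that add atoms: none
Why: Suzuki–Miyaura coupling of an α-iodoenone with an alkenylboronate; the ketal, the free alcohol and the dienone are inert to mild aqueous phosphate.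

Step 9
Reactants: 15 (3'S,4'R,4'aR)-3'-hydroxy-4',4'a-dimethyl-6'-(prop-1-en-2-yl)-3',4'-dihydro-2'H-spiro[[1,3]dioxolane-2,1'-naphthalen]-7'(4'aH)-one; 16 (2Z)-2-methylbut-2-enoic acid (angelic acid)
Product: 18 (3'S,4'R,4'aR)-4',4'a-dimethyl-7'-oxo-6'-(prop-1-en-2-yl)-3',4',4'a,7'-tetrahydro-2'H-spiro[[1,3]dioxolane-2,1'-naphthalen]-3'-yl (2Z)-2-methylbut-2-enoate, via mixed anhydride 17 (not isolated)
Conditions: 16, 2,4,6-trichlorobenzoyl chloride, Et3N, THF, 0 °C, filtered; 15, LiN(SiMe3)2 (1.1 equiv), THF, −78 °C; then the anhydride solution, −78 to 0 °C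
Reagents that add atoms: none
Why: Yamaguchi-type mixed anhydride 17 should acylate the lithium alkoxide of 15 at the angeloyl carbonyl, because the trichlorobenzoyl carbonyl is shielded by two ortho chlorines. Acyl transfer to a preformed alkoxide at low temperature needs neither a nucleophilic catalyst nor heat, the two usual causes of Z-to-E isomerization. O3 is the only hydroxyl because C1 is still a ketal.

Step 10
Reactants: 18 (3'S,4'R,4'aR)-4',4'a-dimethyl-7'-oxo-6'-(prop-1-en-2-yl)-3',4',4'a,7'-tetrahydro-2'H-spiro[[1,3]dioxolane-2,1'-naphthalen]-3'-yl (2Z)-2-methylbut-2-enoate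
Product: 19 (4aR,5R,6S)-4a,5-dimethyl-2,8-dioxo-3-(prop-1-en-2-yl)-2,4a,5,6,7,8-hexahydronaphthalen-6-yl (2Z)-2-methylbut-2-enoate
Conditions: PPTS (0.3 equiv), acetone/H2O (10:1), 50 °C
Reagents that add atoms: water, O
Why: Acid-catalysed ketal hydrolysis; no free hydroxyl is present at this stage, and weakly acidic conditions should spare the Z-enoate, the isopropenyl group and the β-acyloxy ketone that is formed.

Step 11
Reactants: 19 (4aR,5R,6S)-4a,5-dimethyl-2,8-dioxo-3-(prop-1-en-2-yl)-2,4a,5,6,7,8-hexahydronaphthalen-6-yl (2Z)-2-methylbut-2-enoate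
Product: 20 (4aR,5R,6S,8R)-8-hydroxy-4a,5-dimethyl-2-oxo-3-(prop-1-en-2-yl)-2,4a,5,6,7,8-hexahydronaphthalen-6-yl (2Z)-2-methylbut-2-enoate
Conditions: NaBH4 (1.0 equiv), CeCl3·7H2O (1.2 equiv), MeOH/CH2Cl2, −78 °C
Reagents that add atoms: none
Why: Luche 1,2-reduction; the C1 carbonyl (conjugated with one alkene) is more electrophilic than the cross-conjugated C8 carbonyl, which is also flanked by the isopropenyl group. Hydride should enter anti to the axial C5 methyl and the axial 3-ester, giving the axial 1β alcohol, as in the reduction of 6-oxo steroids to 6β alcohols. The cold, non-basic conditions should spare the β-acyloxy ketone and the Z-enoate.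

Step 12
Reactants: 20 (4aR,5R,6S,8R)-8-hydroxy-4a,5-dimethyl-2-oxo-3-(prop-1-en-2-yl)-2,4a,5,6,7,8-hexahydronaphthalen-6-yl (2Z)-2-methylbut-2-enoate
Product: 22 (4aR,5R,6S,8R)-8-hydroxy-3-(2-hydroperoxypropan-2-yl)-4a,5-dimethyl-2-oxo-2,4a,5,6,7,8-hexahydronaphthalen-6-yl (2Z)-2-methylbut-2-enoate, via triethylsilyl peroxide 21 (not isolated)
Conditions: Co(acac)2 (15 mol%), O2 (1 atm), Et3SiH (2.5 equiv), 1,2-dichloroethane, rt; then MeOH, PPTS (cat.), 0 °C
Reagents that add atoms: dioxygen, O=O
Why: Isayama–Mukaiyama hydroperoxysilylation: a cobalt hydride transfers a hydrogen atom to the terminal CH2 of the isopropenyl group (the only 1,1-disubstituted alkene, and part of a diene), the tertiary C11 radical is trapped by O2, and the peroxyl radical is reduced and silylated; mild methanolysis then frees the hydroperoxide. The trisubstituted, electron-poor enone and angelate alkenes should react much more slowly, and no stereocenter is formed.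

## Compound list

1 | 5-hydroxy-2-methylbenzoic acid | Cc1ccc(O)cc1C(=O)O | starting material
2 | 1-(5-hydroxy-2-methylphenyl)ethan-1-one | Cc1ccc(O)cc1C(C)=O | intermediate
3 | 2,3-dibromoprop-1-ene | C=C(Br)CBr | starting material
4 | dilithium enolate phenolate of 2 (lithium 3-[1-(lithiooxy)ethenyl]-4-methylphenolate) | [Li]Oc1ccc(C)c(c1)C(=C)O[Li] | intermediate (not isolated)
5 | 4-bromo-1-(5-hydroxy-2-methylphenyl)pent-4-en-1-one | Cc1ccc(O)cc1C(=O)CCC(Br)=C | intermediate
6 | 3-[2-(3-bromobut-3-en-1-yl)-1,3-dioxolan-2-yl]-4-methylphenol | Cc1ccc(O)cc1C1(CCC(Br)=C)OCCO1 | intermediate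
7 | (4'aR)-4'a-methyl-4'-methylidene-3',4'-dihydro-2'H-spiro[[1,3]dioxolane-2,1'-naphthalen]-7'(4'aH)-one | C1CC2(OCCO2)C3=CC(=O)C=C[C@]3(C)C1=C | intermediate
8 | (4'aR)-3'-hydroxy-4'a-methyl-4'-methylidene-3',4'-dihydro-2'H-spiro[[1,3]dioxolane-2,1'-naphthalen]-7'(4'aH)-one (both C3' epimers) | OC1CC2(OCCO2)C3=CC(=O)C=C[C@]3(C)C1=C | intermediate (not isolated)
9 | (4'aR)-4'a-methyl-4'-methylidene-2'H-spiro[[1,3]dioxolane-2,1'-naphthalene]-3',7'(4'H,4'aH)-dione | O=C1CC2(OCCO2)C3=CC(=O)C=C[C@]3(C)C1=C | intermediate
10 | lithium enolate of 11 (C3'–OLi, C3'=C4') | [Li]OC=1CC2(OCCO2)C3=CC(=O)C=C[C@]3(C)C=1C | intermediate (not isolated)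
11 | (4'R,4'aR)-4',4'a-dimethyl-2'H-spiro[[1,3]dioxolane-2,1'-naphthalene]-3',7'(4'H,4'aH)-dione | O=C1CC2(OCCO2)C3=CC(=O)C=C[C@]3(C)[C@H]1C | intermediate (not isolated)
12 | (3'S,4'R,4'aR)-3'-hydroxy-4',4'a-dimethyl-3',4'-dihydro-2'H-spiro[[1,3]dioxolane-2,1'-naphthalen]-7'(4'aH)-one | O[C@H]1CC2(OCCO2)C3=CC(=O)C=C[C@]3(C)[C@H]1C | intermediate
13 | (3'S,4'R,4'aS)-3'-hydroxy-6'-iodo-4',4'a-dimethyl-3',4'-dihydro-2'H-spiro[[1,3]dioxolane-2,1'-naphthalen]-7'(4'aH)-one | O[C@H]1CC2(OCCO2)C3=CC(=O)C(I)=C[C@]3(C)[C@H]1C | intermediate
14 | 4,4,5,5-tetramethyl-2-(prop-1-en-2-yl)-1,3,2-dioxaborolane | CC(=C)B1OC(C)(C)C(C)(C)O1 | starting material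
15 | (3'S,4'R,4'aR)-3'-hydroxy-4',4'a-dimethyl-6'-(prop-1-en-2-yl)-3',4'-dihydro-2'H-spiro[[1,3]dioxolane-2,1'-naphthalen]-7'(4'aH)-one | O[C@H]1CC2(OCCO2)C3=CC(=O)C(C(C)=C)=C[C@]3(C)[C@H]1C | intermediate
16 | (2Z)-2-methylbut-2-enoic acid (angelic acid) | C/C=C(/C)C(=O)O | starting material
17 | (2Z)-2-methylbut-2-enoic 2,4,6-trichlorobenzoic anhydride | C/C=C(/C)C(=O)OC(=O)c1c(Cl)cc(Cl)cc1Cl | intermediate (not isolated)
18 | (3'S,4'R,4'aR)-4',4'a-dimethyl-7'-oxo-6'-(prop-1-en-2-yl)-3',4',4'a,7'-tetrahydro-2'H-spiro[[1,3]dioxolane-2,1'-naphthalen]-3'-yl (2Z)-2-methylbut-2-enoate | C/C=C(/C)C(=O)O[C@H]1CC2(OCCO2)C3=CC(=O)C(C(C)=C)=C[C@]3(C)[C@H]1C | intermediate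
19 | (4aR,5R,6S)-4a,5-dimethyl-2,8-dioxo-3-(prop-1-en-2-yl)-2,4a,5,6,7,8-hexahydronaphthalen-6-yl (2Z)-2-methylbut-2-enoate | C/C=C(/C)C(=O)O[C@H]1CC(=O)C2=CC(=O)C(C(C)=C)=C[C@]2(C)[C@H]1C | intermediate
20 | (4aR,5R,6S,8R)-8-hydroxy-4a,5-dimethyl-2-oxo-3-(prop-1-en-2-yl)-2,4a,5,6,7,8-hexahydronaphthalen-6-yl (2Z)-2-methylbut-2-enoate | C/C=C(/C)C(=O)O[C@H]1C[C@@H](O)C2=CC(=O)C(C(C)=C)=C[C@]2(C)[C@H]1C | intermediate
21 | (4aR,5R,6S,8R)-8-hydroxy-4a,5-dimethyl-2-oxo-3-{2-[(triethylsilyl)peroxy]propan-2-yl}-2,4a,5,6,7,8-hexahydronaphthalen-6-yl (2Z)-2-methylbut-2-enoate | C/C=C(/C)C(=O)O[C@H]1C[C@@H](O)C2=CC(=O)C(C(C)(C)OO[Si](CC)(CC)CC)=C[C@]2(C)[C@H]1C | intermediate (not isolated)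
22 | (4aR,5R,6S,8R)-8-hydroxy-3-(2-hydroperoxypropan-2-yl)-4a,5-dimethyl-2-oxo-2,4a,5,6,7,8-hexahydronaphthalen-6-yl (2Z)-2-methylbut-2-enoate (CNP0300636.1) | C/C=C(/C)C(=O)O[C@H]1C[C@@H](O)C2=CC(=O)C(C(C)(C)OO)=C[C@]2(C)[C@H]1C | target

## Step count and least certain steps

Total step count: 12. Longest linear sequence: 12 steps (1 to 22); 3, 14 and 16 are purchased.

Step 4 (key step). Most likely failure: loss of site selectivity in the C–C bond formation, that is, coupling at C9 (ortho to the phenolate oxygen, unsubstituted) followed by rearomatization. Both C5 and C9 are one bond from the tether, and C9 needs no quaternary carbon to be formed. A second concern is slow reductive elimination to a quaternary carbon next to the ketal, and the sense and level of induction with an alkenyl bromide are not assured. Fallback (blocking strategy), from 5 back to 7: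
- Chlorinate both positions ortho to the hydroxyl of 5 (N-chlorosuccinimide, cat. i-Pr2NH, CH2Cl2) to give 4-bromo-1-(2,4-dichloro-3-hydroxy-6-methylphenyl)pent-4-en-1-one F1.
- Ketalize as in step 3 to 3-[2-(3-bromobut-3-en-1-yl)-1,3-dioxolan-2-yl]-2,6-dichloro-4-methylphenol F2.
- Cyclize under the conditions of step 4 to (4'aR)-6',8'-dichloro-4'a-methyl-4'-methylidene-3',4'-dihydro-2'H-spiro[[1,3]dioxolane-2,1'-naphthalen]-7'(4'aH)-one F3. With both ortho carbons blocked, only the para carbon can be alkenylated without creating a chlorine-bearing quaternary carbon.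
- Remove both vinylic chlorines by palladium-catalysed transfer hydrogenolysis (Pd(OAc)2, PPh3, HCO2Na, DMF) to rejoin the route at 7.

Step 12. Most likely failure: capture of the delocalized allylic radical by O2 at C6 instead of C11, or hydrogen-atom transfer to the enone alkenes. The radical formed at C11 is conjugated with C6=C7, and the cobalt hydride is not fully selective. Fallback (change from radical to pericyclic oxygenation), from 20 back to 22:
- Add H2 in a 1,4 sense across the C6=C7–C11=C12 diene of 20 (H2, Cr(CO)3(η6-naphthalene) cat., THF) to give (4aR,5R,6S,8R)-8-hydroxy-4a,5-dimethyl-2-oxo-3-(propan-2-ylidene)-2,3,4,4a,5,6,7,8-octahydronaphthalen-6-yl (2Z)-2-methylbut-2-enoate F7.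
- Carry out a Schenck ene reaction with singlet oxygen (O2, tetraphenylporphyrin, visible light, CH2Cl2, 0 °C). In an α,β-unsaturated ketone, hydrogen should be abstracted from the group geminal to the carbonyl (C6–H) with O–O bonding at C11, which gives 22 directly.

Step 9. Most likely failure: Z-to-E isomerization of the acyl group during transfer, or failure to acylate the hindered axial alkoxide. O3 is flanked by the C4 methyl and is 1,3-diaxial to the C5 methyl and a ketal oxygen. Fallback (build the Z-alkene on the ester instead of transferring it), from 15 back to 18: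
- Esterify 15 with 2-[bis(2,2,2-trifluoroethoxy)phosphoryl]propanoic acid (DCC, DMAP, CH2Cl2) to give (3'S,4'R,4'aR)-4',4'a-dimethyl-7'-oxo-6'-(prop-1-en-2-yl)-3',4',4'a,7'-tetrahydro-2'H-spiro[[1,3]dioxolane-2,1'-naphthalen]-3'-yl 2-[bis(2,2,2-trifluoroethoxy)phosphoryl]propanoate F5.
- Run a Still–Gennari olefination with acetaldehyde (KN(SiMe3)2, 18-crown-6, THF, −78 °C), which should give the Z-enoate 18.

Step 6. Most likely failure: epimerization at C4 by proton exchange between ketone 11 and enolate 10 before the second hydride arrives, or conjugate reduction of the C6=C7 alkene by excess hydride. Fallback (set C3 first, then C4 by hydrogenation instead of enolate protonation), from 9 back to 12: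
- Reduce enone 9 in the 1,2 sense (NaBH4, CeCl3·7H2O, MeOH, −78 °C; hydride anti to the C5 methyl) to (3'S,4'aR)-3'-hydroxy-4'a-methyl-4'-methylidene-3',4'-dihydro-2'H-spiro[[1,3]dioxolane-2,1'-naphthalen]-7'(4'aH)-one F4.
- Hydrogenate the exocyclic alkene from the face opposite the C5 methyl (H2, RhCl(PPh3)3, benzene) to give 12.

Step 11. Most likely failure: poor site selectivity between the C1 and C8 carbonyls (over-reduction), since both are conjugated ketones. Fallback (reduce both, re-oxidize one), from 19 back to 20:
- Reduce both carbonyls of 19 (NaBH4 excess, CeCl3·7H2O, MeOH, −40 °C) to (4aR,5R,6S,8R)-2,8-dihydroxy-4a,5-dimethyl-3-(prop-1-en-2-yl)-2,4a,5,6,7,8-hexahydronaphthalen-6-yl (2Z)-2-methylbut-2-enoate F6.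
- Oxidize with MnO2 (CH2Cl2, rt). The doubly allylic C2 carbinol should be oxidized much faster than the hindered axial C8 carbinol, giving 20.

## Further compounds

F1 | step 4 | 4-bromo-1-(2,4-dichloro-3-hydroxy-6-methylphenyl)pent-4-en-1-one | Cc1cc(Cl)c(O)c(Cl)c1C(=O)CCC(Br)=C
F2 | step 4 | 3-[2-(3-bromobut-3-en-1-yl)-1,3-dioxolan-2-yl]-2,6-dichloro-4-methylphenol | Cc1cc(Cl)c(O)c(Cl)c1C1(CCC(Br)=C)OCCO1
F3 | step 4 | (4'aR)-6',8'-dichloro-4'a-methyl-4'-methylidene-3',4'-dihydro-2'H-spiro[[1,3]dioxolane-2,1'-naphthalen]-7'(4'aH)-one | C1CC2(OCCO2)C3=C(Cl)C(=O)C(Cl)=C[C@]3(C)C1=C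
F4 | step 6 | (3'S,4'aR)-3'-hydroxy-4'a-methyl-4'-methylidene-3',4'-dihydro-2'H-spiro[[1,3]dioxolane-2,1'-naphthalen]-7'(4'aH)-one | O[C@H]1CC2(OCCO2)C3=CC(=O)C=C[C@]3(C)C1=C
F5 | step 9 | (3'S,4'R,4'aR)-4',4'a-dimethyl-7'-oxo-6'-(prop-1-en-2-yl)-3',4',4'a,7'-tetrahydro-2'H-spiro[[1,3]dioxolane-2,1'-naphthalen]-3'-yl 2-[bis(2,2,2-trifluoroethoxy)phosphoryl]propanoate | CC(C(=O)O[C@H]1CC2(OCCO2)C3=CC(=O)C(C(C)=C)=C[C@]3(C)[C@H]1C)P(=O)(OCC(F)(F)F)OCC(F)(F)F
F6 | step 11 | (4aR,5R,6S,8R)-2,8-dihydroxy-4a,5-dimethyl-3-(prop-1-en-2-yl)-2,4a,5,6,7,8-hexahydronaphthalen-6-yl (2Z)-2-methylbut-2-enoate (both C2 epimers) | C/C=C(/C)C(=O)O[C@H]1C[C@@H](O)C2=CC(O)C(C(C)=C)=C[C@]2(C)[C@H]1C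
F7 | step 12 | (4aR,5R,6S,8R)-8-hydroxy-4a,5-dimethyl-2-oxo-3-(propan-2-ylidene)-2,3,4,4a,5,6,7,8-octahydronaphthalen-6-yl (2Z)-2-methylbut-2-enoate | C/C=C(/C)C(=O)O[C@H]1C[C@@H](O)C2=CC(=O)C(=C(C)C)C[C@]2(C)[C@H]1C
A1 | alternative 1 | (8aS)-8a-methyl-3,4,8,8a-tetrahydronaphthalene-1,6(2H,7H)-dione | C[C@]12CCC(=O)C=C1CCCC2=O
A2 | alternative 1 | (4aR)-4a-methyl-5-methylidene-4,4a,5,6,7,8-hexahydronaphthalen-2(3H)-one | C1CCC2=CC(=O)CC[C@]2(C)C1=C
A3 | alternative 2 | (1R)-1-[(tert-butyldimethylsilyl)oxy]-1-(5-hydroxy-2-methylphenyl)pentan-3-one | CCC(=O)C[C@@H](O[Si](C)(C)C(C)(C)C)c1cc(O)ccc1C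
A4 | alternative 2 | (4aR,8R)-8-[(tert-butyldimethylsilyl)oxy]-4a,5-dimethyl-7,8-dihydronaphthalene-2,6(4aH,5H)-dione (both C5 epimers) | O=C1C[C@@H](O[Si](C)(C)C(C)(C)C)C2=CC(=O)C=C[C@]2(C)C1C
A5 | alternative 3 | (3S,4R)-3-[(tert-butyldimethylsilyl)oxy]-4-(1-methyl-4-oxocyclohexa-2,5-dien-1-yl)pentanal | CC(C)(C)[Si](C)(C)O[C@H]([C@H](C)C1(C)C=CC(=O)C=C1)CC=O
A6 | alternative 3 | (4aR,5R,6S,8aR)-6-[(tert-butyldimethylsilyl)oxy]-4a,5-dimethyl-4a,5,6,7-tetrahydronaphthalene-2,8(1H,8aH)-dione | CC(C)(C)[Si](C)(C)O[C@H]1CC(=O)[C@@H]2CC(=O)C=C[C@]2(C)[C@H]1C
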